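**Retrosynthetic overview**
1. The C3 bromine is installed last, by electrophilic bromination of 4,6-dibromoindole. That indole comes from its 2,3-dihydro form, so the problem reduces to N-Boc-4,6-dibromoindoline.
2. Feature used: in the carbocycle, C4, C5, C6 and C7 carry Br, H, Br, H. This is the same four-carbon pattern as C3 to C6 of 3,5-dibromo-2-pyrone, so only the fusion carbons C3a and C7a are missing.
3. Key disconnection: C3a–C4 and C7–C7a. A pyrone Diels–Alder reaction with the C=C of the pyrrolidine enamine of N-Boc-3-pyrrolidinone forms both bonds, and CO2 and pyrrolidine are extruded.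
4. Ring order: the five-membered nitrogen ring is bought, the benzene ring is built onto it, and the pyrrole ring is made aromatic afterwards.
5. Each cycloaddition partner is one step from commercial material (coumalic acid; N-Boc-3-pyrrolidinone and pyrrolidine).

Key step: step 3

Assumption: the enamine is taken to exist and react with its double bond next to the carbamate nitrogen, as expected for a ketone with a heteroatom on one alpha-carbon and as the C2 alkylation of such enamines indicates. Any isomer with the double bond on the far side can equilibrate with it through the iminium ion.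

**Step 1**
Reactants: 1 coumalic acid (2-oxo-2H-pyran-5-carboxylic acid)
Product: 3 3,5-dibromo-2H-pyran-2-one, via 5-bromo-2-pyrone 2 (not isolated)
Conditions: NBS (2.5 equiv), Bu4NBr (cat.), CHCl3, 50 °C
Reagents that add atoms: N-bromosuccinimide, O=C1CCC(=O)N1Br
Why: Hunsdiecker-type bromodecarboxylation, in which electrophilic bromine attacks C5 ipso (the beta-carbon of the ring enol ether), CO2 leaves to restore the pyrone, and a second equivalent substitutes C3, the other nucleophilic ring carbon; this is a known preparation of the dibromopyrone.

**Step 2**
Reactants: 4 tert-butyl 3-oxopyrrolidine-1-carboxylate; 5 pyrrolidine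
Product: 6 tert-butyl 4-(pyrrolidin-1-yl)-2,3-dihydro-1H-pyrrole-1-carboxylate
Conditions: 5 (1.3 equiv), PhMe, reflux, Dean–Stark; concentrate, co-evaporate with PhMe to strip excess 5; used crude under Ar
Reagents that add atoms: none
Why: Stork enamine condensation with azeotropic removal of water, in which the double bond should settle between C4 and C5, where it is conjugated with both nitrogens, and the Boc group tolerates amine and heat at this temperature.

**Step 3**
Reactants: 3 3,5-dibromo-2H-pyran-2-one; 6 tert-butyl 4-(pyrrolidin-1-yl)-2,3-dihydro-1H-pyrrole-1-carboxylate
Product: 9 tert-butyl 4,6-dibromoindoline-1-carboxylate, via bridged lactone cycloadduct 7 (not isolated), via aminocyclohexadiene 8 (not isolated)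
Conditions: 3 added slowly to 6 (1.5 equiv), PhMe, 4 Å MS, 0 → 23 °C; then AcOH (3 equiv), 110 °C
Reagents that add atoms: none
Why: This is an inverse-electron-demand Diels–Alder reaction followed by two eliminations: the enamine HOMO, largest on the carbon next to the carbamate nitrogen (future C7a), meets the pyrone LUMO at C6, so C7–C7a forms ahead of C3a–C4 in a strongly asynchronous addition that gives bridged lactone 7. Retro-Diels–Alder loss of CO2 gives diene 8, in which both bromines already sit on sp2 carbons, so the only path to aromaticity is loss of the C3a amino group with the C7a hydrogen; these two are cis, and AcOH lets the protonated amine leave by an E1 path through an arenium-type cation. The six-membered ring is closed by an intermolecular (4+2) cycloaddition across the enamine C=C of the five-membered ring, and the closest known reactions are the additions of 3,5-dibromo-2-pyrone to enol ethers and the benzannulation of electron-poor 2-pyrones by enamines of cyclic ketones. The four stereocentres of 7 (cis ring fusion from suprafacial addition, endo or exo) are all erased on aromatisation, so no facial or endo/exo control is needed. The selectivity needed is regiochemical: the tertiary amine is a much stronger donor than the carbamate nitrogen, whose lone pair is engaged by the Boc carbonyl, so the pyrrolidine sets the alkene polarity and places the amine-bearing carbon next to the C–Br of pyrone C3. Slow addition of 3 to excess 6 at low temperature should consume the pyrone before pyrrolidine is released, which protects it from ring opening by free amine.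

**Step 4**
Reactants: 9 tert-butyl 4,6-dibromoindoline-1-carboxylate
Product: 10 4,6-dibromoindoline (4,6-dibromo-2,3-dihydro-1H-indole)
Conditions: CF3CO2H, CH2Cl2, 0 → 23 °C; aq NaHCO3 work-up
Reagents that add atoms: none
Why: Acidolysis of a tert-butyl carbamate (loss of the tert-butyl cation as isobutene, then decarboxylation of the carbamic acid) leaves the aryl bromides untouched and frees the N–H that MnO2 needs, since N-acyl indolines dehydrogenate poorly.

**Step 5**
Reactants: 10 4,6-dibromoindoline
Product: 11 4,6-dibromo-1H-indole
Conditions: activated MnO2 (10 equiv), CH2Cl2, reflux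
Reagents that add atoms: none
Why: Dehydrogenation of an indoline to the indole with MnO2 is a standard aromatisation, placed before the bromination because the aniline-like indoline would direct NBS to C5 and C7.

**Step 6**
Reactants: 11 4,6-dibromo-1H-indole
Product: 12 3,4,6-tribromo-1H-indole
Conditions: NBS (1.0 equiv), DMF, 0 °C, dark
Reagents that add atoms: N-bromosuccinimide, O=C1CCC(=O)N1Br
Why: Electrophilic aromatic substitution goes to C3, the enamine-like and most nucleophilic carbon of an indole, while the carbocycle is deactivated by its two bromines, and one equivalent of NBS in the cold limits attack at C2.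

**Compound list**
1 | coumalic acid | O=C(O)c1ccc(=O)oc1 | starting material
2 | 5-bromo-2H-pyran-2-one | O=c1ccc(Br)co1 | intermediate
3 | 3,5-dibromo-2H-pyran-2-one | O=c1occ(Br)cc1Br | intermediate
4 | tert-butyl 3-oxopyrrolidine-1-carboxylate | CC(C)(C)OC(=O)N1CCC(=O)C1 | starting material
5 | pyrrolidine | C1CCNC1 | starting material
6 | tert-butyl 4-(pyrrolidin-1-yl)-2,3-dihydro-1H-pyrrole-1-carboxylate | CC(C)(C)OC(=O)N1CCC(=C1)N1CCCC1 | intermediate
7 | bridged lactone cycloadduct: N-Boc-hexahydroindole in which C4 and C7 are bridged by C(=O)–O (carbonyl on C4, oxygen on C7), Br on C4 and C6, C5=C6 double bond, pyrrolidin-1-yl on C3a, H on C7a, cis ring fusion; racemic, drawn as the isomer with the carbamate ring endo (the exo isomer converges on the same 8) | CC(C)(C)OC(=O)N1CC[C@@]2(N3CCCC3)[C@@H]1[C@@H]1OC(=O)[C@@]2(Br)C=C1Br | intermediate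
8 | tert-butyl 4,6-dibromo-3a-(pyrrolidin-1-yl)-2,3,3a,7a-tetrahydro-1H-indole-1-carboxylate, cis-fused, racemic | CC(C)(C)OC(=O)N1CC[C@@]2(N3CCCC3)[C@@H]1C=C(Br)C=C2Br | intermediate
9 | tert-butyl 4,6-dibromoindoline-1-carboxylate | CC(C)(C)OC(=O)N1CCc2c(Br)cc(Br)cc21 | intermediate
10 | 4,6-dibromoindoline | Brc1cc(Br)c2CCNc2c1 | intermediate
11 | 4,6-dibromo-1H-indole | Brc1cc(Br)c2cc[nH]c2c1 | intermediate
12 | 3,4,6-tribromo-1H-indole | Brc1cc(Br)c2c(Br)c[nH]c2c1 | target

**Total step count:** 6
**Longest linear sequence:** 5 (step 1 or step 2, then steps 3 to 6)

**Steps most likely to fail**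

Step 3.
- Risk: the cycloaddition may stall where a bond must form between two fully substituted carbons (C3a and C4). It may also reverse by retro-Mannich cleavage, lose the pyrone to ring opening by amine, or lose regiocontrol through migration of the enamine double bond.
- Fallback: the benzene ring is bought instead of built, and the pyrrole ring is closed by a Leimgruber–Batcho indole synthesis. The fallback sets out from pyrrolidine 5, now the amine partner of the enamine-forming step, and returns at 11.
- Commercial 4-bromo-2-nitrotoluene is brominated at the free position ortho to the methyl group and meta to the nitro group (NBS, H2SO4) to give 2,4-dibromo-6-nitrotoluene F1.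
- F1 is condensed with Me2NCH(OMe)2 and 5 in DMF at 110 °C to give (E)-1-[2-(2,4-dibromo-6-nitrophenyl)ethenyl]pyrrolidine F2.
- Reduction of the nitro group with Fe powder in AcOH spares the C–Br bonds and closes the ring with release of the amine, giving 11. Steps 4 and 5 are then not needed.

Step 2.
- Risk: the double bond may settle away from the carbamate nitrogen, the ketone may self-condense under amine catalysis, or the enamine may hydrolyse on handling.
- Fallback: the C–N bond is made by cross-coupling on an alkene of fixed position instead of by condensation. It sets out from 4 and returns at 6.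
- Ketone 4 is deprotonated with LiN(SiMe3)2 and trapped with PhNTf2 (THF, −78 °C). The enol triflates do not interconvert and can be separated on silica.
- Only tert-butyl 4-(trifluoromethylsulfonyloxy)-2,3-dihydro-1H-pyrrole-1-carboxylate F3 is carried on. It is coupled with 5 (Pd2(dba)3, BINAP, Cs2CO3, PhMe, 80 °C) in a Buchwald–Hartwig-type amination of an alkenyl triflate, giving 6.

Step 6.
- Risk: attack at C3 is slowed by the peri C4 bromine, so further bromination at C2 may compete. The N–H 3-bromoindole may also degrade under acid or light during isolation.
- Fallback: a protect, brominate, deprotect sequence that sets out from 11 and returns at 12.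
- Compound 11 is silylated (NaH, iPr3SiCl, THF, 0 °C) to give 4,6-dibromo-1-(triisopropylsilyl)-1H-indole F4. The bulky silyl group shields C2 and blocks N-bromination.
- NBS in THF at −78 °C should then give 3,4,6-tribromo-1-(triisopropylsilyl)-1H-indole F5, which is stable to chromatography.
- Bu4NF in THF at 0 °C releases 12.

**Further compounds**
F1 | step 3 | 2,4-dibromo-6-nitrotoluene | Cc1c(Br)cc(Br)cc1[N+](=O)[O-]
F2 | step 3 | (E)-1-[2-(2,4-dibromo-6-nitrophenyl)ethenyl]pyrrolidine | O=[N+]([O-])c1cc(Br)cc(Br)c1/C=C/N1CCCC1
F3 | step 2 | tert-butyl 4-(trifluoromethylsulfonyloxy)-2,3-dihydro-1H-pyrrole-1-carboxylate | CC(C)(C)OC(=O)N1CCC(=C1)OS(=O)(=O)C(F)(F)F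
F4 | step 6 | 4,6-dibromo-1-(triisopropylsilyl)-1H-indole | CC(C)[Si](C(C)C)(C(C)C)n1ccc2c(Br)cc(Br)cc21
F5 | step 6 | 3,4,6-tribromo-1-(triisopropylsilyl)-1H-indole | CC(C)[Si](C(C)C)(C(C)C)n1cc(Br)c2c(Br)cc(Br)cc21
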